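**Plan**

- Ring B is the central benzene (B1 CH2CH2-aryl, B2 H, B3 OMe, B4 4-hydroxybenzyl, B5 OH, B6 4-hydroxybenzyl). B3 is an oxygen-bearing carbon between B2 and B4, with a second oxygen meta to it at B5, so B3 and its oxygen can be carbon monoxide and the B5 oxygen a migrated ester oxygen.
- The retrosynthesis cuts B3–B4 and B3–B2 (carbonylative [5+1] closure of ring B from a 3-acetoxy-1,4-enyne with an aroyl-capped alkyne; the B4 benzylic CH2 is carried as C=O). It then cuts the carbinol–alkyne bond (acetylide + enone), the carbinol–alkene bond (alkenyl Grignard + Weinreb amide) and ArCH2–CH2 (benzyl Grignard + 2,3-dibromopropene).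
- Forward: alkenyl bromide 4 and amide 7 give enone 9; alkyne 12 is added, then acetylation, desilylation and oxidation give enynone 18. Ring B, the only ring made, closes in step 10; the three outer benzene rings are bought. O-methylation, deacetylation and hydrogenolysis finish the synthesis.
- Stereochemistry: the target has no stereocenter; the centres in 11–18 are carried racemic and are erased by oxidation (step 9) and aromatization (step 10).

Key step: step 10

Remark: CDI, ethynylmagnesium bromide solution, TBSCl and the other reagents named in the Conditions lines are taken as commercial.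

**Step 1**
Reactants: 1 3-methoxybenzyl chloride; 2 2,3-dibromopropene
Product: 4 2-bromo-4-(3-methoxyphenyl)but-1-ene, via 3-methoxybenzylmagnesium chloride 3 (not isolated)
Conditions: Mg, Et2O, 0 °C to rt; then 2, CuI (5 mol %), Et2O/THF, 0 °C to rt
Reagents that add atoms: none
Why: The benzylic Grignard reagent should displace the allylic bromide of 2,3-dibromopropene (copper-assisted allylic substitution, SN2 and SN2' giving the same product) while the vinylic bromide stays untouched.

**Step 2**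
Reactants: 5 4-(benzyloxy)phenylacetic acid
Product: 7 2-[4-(benzyloxy)phenyl]-N-methoxy-N-methylacetamide, via acyl imidazole 6 (not isolated)
Conditions: CDI, CH2Cl2, rt; then MeNH(OMe)·HCl, rt
Reagents that add atoms: N,O-dimethylhydroxylamine hydrochloride, CNOC.Cl
Why: Activation of the acid as its acyl imidazole and aminolysis is a standard Weinreb amide synthesis that leaves the benzyl ether alone.

**Step 3**
Reactants: 4 2-bromo-4-(3-methoxyphenyl)but-1-ene; 7 2-[4-(benzyloxy)phenyl]-N-methoxy-N-methylacetamide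
Product: 9 1-[4-(benzyloxy)phenyl]-5-(3-methoxyphenyl)-3-methylidenepentan-2-one, via alkenylmagnesium bromide 8 (not isolated)
Conditions: Mg (I2-activated), THF, 40 °C; then 7, THF, −20 to 0 °C; cold 1 M HCl quench
Reagents that add atoms: none
Why: In this Weinreb ketone synthesis the chelated tetrahedral adduct prevents over-addition, the Grignard reagent is mild enough to add to the amide instead of deprotonating its benzylic CH2, and the acidic quench protonates the released amine so that it cannot add to the new enone.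

**Step 4**
Reactants: 10 4-(benzyloxy)benzaldehyde
Product: 11 1-[4-(benzyloxy)phenyl]prop-2-yn-1-ol (racemic)
Conditions: HC≡CMgBr, THF, 0 °C to rt; aq. NH4Cl
Reagents that add atoms: ethynylmagnesium bromide, C#C[Mg]Br
Why: Grignard 1,2-addition to a non-enolizable aromatic aldehyde is reliable, and the new centre is formed racemic on purpose because it is oxidized away in step 9.

**Step 5**
Reactants: 11 1-[4-(benzyloxy)phenyl]prop-2-yn-1-ol
Product: 12 {1-[4-(benzyloxy)phenyl]prop-2-yn-1-yl}oxy(tert-butyl)dimethylsilane (racemic)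
Conditions: TBSCl, imidazole, DMF, rt
Reagents that add atoms: tert-butyldimethylsilyl chloride, CC(C)(C)[Si](C)(C)Cl
Why: Imidazole-promoted silylation of a secondary alcohol is standard and masks the hydroxyl so that only the alkyne C–H is metalated next.

**Step 6**
Reactants: 12 {1-[4-(benzyloxy)phenyl]prop-2-yn-1-yl}oxy(tert-butyl)dimethylsilane; 9 1-[4-(benzyloxy)phenyl]-5-(3-methoxyphenyl)-3-methylidenepentan-2-one
Product: 15 3-[4-(benzyloxy)benzyl]-6-[4-(benzyloxy)phenyl]-6-[(tert-butyldimethylsilyl)oxy]-2-[2-(3-methoxyphenyl)ethyl]hex-1-en-4-yn-3-ol (racemic diastereomer mixture), via lithium acetylide 13 (not isolated), via dichlorocerium acetylide 14 (not isolated)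
Conditions: n-BuLi, THF, −78 °C; anhydrous CeCl3, THF, −78 °C; then 9, −78 °C; aq. NH4Cl
Reagents that add atoms: none
Why: The alkynylcerium reagent is much less basic than the lithium acetylide, so it should add 1,2 to the carbonyl of 9 instead of deprotonating the benzylic α-CH2 or adding in conjugate fashion (organocerium carbonyl addition); the two centres are uncontrolled and irrelevant because steps 9 and 10 remove them.

**Step 7**
Reactants: 15 3-[4-(benzyloxy)benzyl]-6-[4-(benzyloxy)phenyl]-6-[(tert-butyldimethylsilyl)oxy]-2-[2-(3-methoxyphenyl)ethyl]hex-1-en-4-yn-3-ol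
Product: 16 3-[4-(benzyloxy)benzyl]-6-[4-(benzyloxy)phenyl]-6-[(tert-butyldimethylsilyl)oxy]-2-[2-(3-methoxyphenyl)ethyl]hex-1-en-4-yn-3-yl acetate (racemic diastereomer mixture)
Conditions: Ac2O, DMAP, Et3N, CH2Cl2, rt to 40 °C
Reagents that add atoms: acetic anhydride, CC(=O)OC(C)=O
Why: DMAP-catalysed acylation is the usual way to esterify tertiary propargylic alcohols, and the only other hydroxyl is silylated.

**Step 8**
Reactants: 16 3-[4-(benzyloxy)benzyl]-6-[4-(benzyloxy)phenyl]-6-[(tert-butyldimethylsilyl)oxy]-2-[2-(3-methoxyphenyl)ethyl]hex-1-en-4-yn-3-yl acetate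
Product: 17 3-[4-(benzyloxy)benzyl]-6-[4-(benzyloxy)phenyl]-6-hydroxy-2-[2-(3-methoxyphenyl)ethyl]hex-1-en-4-yn-3-yl acetate (racemic diastereomer mixture)
Conditions: TBAF, AcOH, THF, 0 °C to rt
Reagents that add atoms: none
Why: Buffered fluoride cleaves the silyl ether without touching the tertiary acetate, and the linear alkyne between the two oxygens rules out acetyl migration.

**Step 9**
Reactants: 17 3-[4-(benzyloxy)benzyl]-6-[4-(benzyloxy)phenyl]-6-hydroxy-2-[2-(3-methoxyphenyl)ethyl]hex-1-en-4-yn-3-yl acetate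
Product: 18 3-[4-(benzyloxy)benzyl]-6-[4-(benzyloxy)phenyl]-2-[2-(3-methoxyphenyl)ethyl]-6-oxohex-1-en-4-yn-3-yl acetate (racemic)
Conditions: MnO2, CH2Cl2, rt
Reagents that add atoms: none
Why: Activated MnO2 selectively oxidizes the benzylic propargylic secondary alcohol to the ynone under neutral conditions that spare the tertiary acetate and the alkene, and it removes the centre at C6.

**Step 10**
Reactants: 18 3-[4-(benzyloxy)benzyl]-6-[4-(benzyloxy)phenyl]-2-[2-(3-methoxyphenyl)ethyl]-6-oxohex-1-en-4-yn-3-yl acetate; 19 carbon monoxide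
Product: 21 6-[4-(benzyloxy)benzyl]-2-[4-(benzyloxy)benzoyl]-3-hydroxy-5-[2-(3-methoxyphenyl)ethyl]phenyl acetate, via cyclohexa-2,4-dienone tautomer 20 (not isolated)
Conditions: [Rh(CO)2Cl]2 (5 mol %), CO (1 atm), ClCH2CH2Cl, 60 °C
Reagents that add atoms: none
Why: Proposed new method: the monovalent rhodium complex [Rh(CO)2Cl]2 should activate the alkyne of 18 so that the acetate carbonyl oxygen attacks C4, the β-carbon of the ynone, and the ester shifts from C3 to C4 through a five-membered dioxolenium ion, leaving a rhodium carbene at C5 conjugated with the new C3=C4 bond and the C1=C2 alkene. CO insertion at the carbene gives a dienyl ketene (or the equivalent acyl rhodacycle), and ring B closes by 6π electrocyclization (or reductive elimination), forming the bonds from the CO carbon to C5 and to C1, which are B3–B4 and B3–B2; dienone 20 then enolizes to the phenol. The closest known reaction type is the rhodium-catalysed [5+1] carbonylative benzannulation of 3-acyloxy-1,4-enynes with CO to resorcinol monoesters, shown for terminal alkynes and not for an aroyl-capped internal alkyne carrying a tertiary acetate. No stereocenter is formed, and the one at C3 disappears on aromatization. The step needs a 1,2- and not a 1,3-acyloxy shift, which the aroyl group secures because attack at the ynone β-carbon is the conjugate mode, and it needs the carbene and the alkene cis across C3=C4, which the allyl-cation character of the vinyl carbene or reversible ester migration should allow. The CO oxygen emerges free at B3 and the migrated acetate sits at B5, so the two ring oxygens are differentiated.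

**Step 11**
Reactants: 21 6-[4-(benzyloxy)benzyl]-2-[4-(benzyloxy)benzoyl]-3-hydroxy-5-[2-(3-methoxyphenyl)ethyl]phenyl acetate
Product: 22 6-[4-(benzyloxy)benzyl]-2-[4-(benzyloxy)benzoyl]-3-methoxy-5-[2-(3-methoxyphenyl)ethyl]phenyl acetate
Conditions: MeOH, PPh3, DIAD, THF, 0 °C to rt
Reagents that add atoms: methanol, CO
Why: Mitsunobu etherification methylates the acidic ortho-acyl phenol without carbonate base or alkoxide, so the neighbouring aryl acetate should neither cleave nor scramble.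

**Step 12**
Reactants: 22 6-[4-(benzyloxy)benzyl]-2-[4-(benzyloxy)benzoyl]-3-methoxy-5-[2-(3-methoxyphenyl)ethyl]phenyl acetate
Product: 23 {3-[4-(benzyloxy)benzyl]-2-hydroxy-6-methoxy-4-[2-(3-methoxyphenyl)ethyl]phenyl}[4-(benzyloxy)phenyl]methanone
Conditions: K2CO3, MeOH, rt; aq. NH4Cl
Reagents that add atoms: none
Why: Base-catalysed transesterification of an aryl acetate with methanol is fast, while the methyl and benzyl ethers and the diaryl ketone are inert.

**Step 13**
Reactants: 23 {3-[4-(benzyloxy)benzyl]-2-hydroxy-6-methoxy-4-[2-(3-methoxyphenyl)ethyl]phenyl}[4-(benzyloxy)phenyl]methanone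
Product: 24 2,6-bis(4-hydroxybenzyl)-3-methoxy-5-[2-(3-methoxyphenyl)ethyl]phenol
Conditions: H2 (3 atm), 10% Pd/C, EtOH/AcOH, cat. HCl, rt to 40 °C
Reagents that add atoms: none
Why: Hydrogenolysis over Pd/C cleaves both aryl benzyl ethers and, in acidic medium, takes the electron-rich diaryl ketone through the benzhydrol to the diarylmethane, the carbinol C–O bond being activated by the ortho- and para-hydroxyl groups (benzylic hydrogenolysis).

**Compound list**

1 | 3-methoxybenzyl chloride | COc1cccc(CCl)c1 | starting material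
2 | 2,3-dibromopropene | BrCC(Br)=C | starting material
3 | 3-methoxybenzylmagnesium chloride (not isolated) | COc1cccc(C[Mg]Cl)c1 | intermediate
4 | 2-bromo-4-(3-methoxyphenyl)but-1-ene | C=C(Br)CCc1cccc(OC)c1 | intermediate
5 | 4-(benzyloxy)phenylacetic acid | OC(=O)Cc1ccc(OCc2ccccc2)cc1 | starting material
6 | 2-[4-(benzyloxy)phenyl]-1-(imidazol-1-yl)ethanone (acyl imidazole, not isolated) | O=C(Cc1ccc(OCc2ccccc2)cc1)n1ccnc1 | intermediate
7 | 2-[4-(benzyloxy)phenyl]-N-methoxy-N-methylacetamide | CON(C)C(=O)Cc1ccc(OCc2ccccc2)cc1 | intermediate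
8 | [4-(3-methoxyphenyl)but-1-en-2-yl]magnesium bromide (not isolated) | Br[Mg]C(=C)CCc1cccc(OC)c1 | intermediate
9 | 1-[4-(benzyloxy)phenyl]-5-(3-methoxyphenyl)-3-methylidenepentan-2-one | C=C(CCc1cccc(OC)c1)C(=O)Cc1ccc(OCc2ccccc2)cc1 | intermediate
10 | 4-(benzyloxy)benzaldehyde | O=Cc1ccc(OCc2ccccc2)cc1 | starting material
11 | 1-[4-(benzyloxy)phenyl]prop-2-yn-1-ol (racemic) | C#CC(O)c1ccc(OCc2ccccc2)cc1 | intermediate
12 | {1-[4-(benzyloxy)phenyl]prop-2-yn-1-yl}oxy(tert-butyl)dimethylsilane (racemic) | C#CC(O[Si](C)(C)C(C)(C)C)c1ccc(OCc2ccccc2)cc1 | intermediate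
13 | lithium acetylide of 12 (not isolated) | [Li]C#CC(O[Si](C)(C)C(C)(C)C)c1ccc(OCc2ccccc2)cc1 | intermediate
14 | dichlorocerium acetylide of 12 (not isolated) | Cl[Ce](Cl)C#CC(O[Si](C)(C)C(C)(C)C)c1ccc(OCc2ccccc2)cc1 | intermediate
15 | 3-[4-(benzyloxy)benzyl]-6-[4-(benzyloxy)phenyl]-6-[(tert-butyldimethylsilyl)oxy]-2-[2-(3-methoxyphenyl)ethyl]hex-1-en-4-yn-3-ol (racemic, diastereomer mixture) | OC(Cc1ccc(OCc2ccccc2)cc1)(C#CC(O[Si](C)(C)C(C)(C)C)c1ccc(OCc2ccccc2)cc1)C(=C)CCc1cccc(OC)c1 | intermediate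
16 | 3-[4-(benzyloxy)benzyl]-6-[4-(benzyloxy)phenyl]-6-[(tert-butyldimethylsilyl)oxy]-2-[2-(3-methoxyphenyl)ethyl]hex-1-en-4-yn-3-yl acetate (racemic, diastereomer mixture) | CC(=O)OC(Cc1ccc(OCc2ccccc2)cc1)(C#CC(O[Si](C)(C)C(C)(C)C)c1ccc(OCc2ccccc2)cc1)C(=C)CCc1cccc(OC)c1 | intermediate
17 | 3-[4-(benzyloxy)benzyl]-6-[4-(benzyloxy)phenyl]-6-hydroxy-2-[2-(3-methoxyphenyl)ethyl]hex-1-en-4-yn-3-yl acetate (racemic, diastereomer mixture) | CC(=O)OC(Cc1ccc(OCc2ccccc2)cc1)(C#CC(O)c1ccc(OCc2ccccc2)cc1)C(=C)CCc1cccc(OC)c1 | intermediate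
18 | 3-[4-(benzyloxy)benzyl]-6-[4-(benzyloxy)phenyl]-2-[2-(3-methoxyphenyl)ethyl]-6-oxohex-1-en-4-yn-3-yl acetate (racemic) | CC(=O)OC(Cc1ccc(OCc2ccccc2)cc1)(C#CC(=O)c1ccc(OCc2ccccc2)cc1)C(=C)CCc1cccc(OC)c1 | intermediate
19 | carbon monoxide | [C-]#[O+] | starting material
20 | 2-[4-(benzyloxy)benzoyl]-6-[4-(benzyloxy)benzyl]-5-[2-(3-methoxyphenyl)ethyl]-3-oxocyclohexa-1,5-dien-1-yl acetate (dienone tautomer, not isolated) | O=C1CC(CCc2cccc(OC)c2)=C(Cc2ccc(OCc3ccccc3)cc2)C(OC(C)=O)=C1C(=O)c1ccc(OCc2ccccc2)cc1 | intermediate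
21 | 6-[4-(benzyloxy)benzyl]-2-[4-(benzyloxy)benzoyl]-3-hydroxy-5-[2-(3-methoxyphenyl)ethyl]phenyl acetate | COc1cccc(CCc2cc(O)c(C(=O)c3ccc(OCc4ccccc4)cc3)c(OC(C)=O)c2Cc2ccc(OCc3ccccc3)cc2)c1 | intermediate
22 | 6-[4-(benzyloxy)benzyl]-2-[4-(benzyloxy)benzoyl]-3-methoxy-5-[2-(3-methoxyphenyl)ethyl]phenyl acetate | COc1cccc(CCc2cc(OC)c(C(=O)c3ccc(OCc4ccccc4)cc3)c(OC(C)=O)c2Cc2ccc(OCc3ccccc3)cc2)c1 | intermediate
23 | {3-[4-(benzyloxy)benzyl]-2-hydroxy-6-methoxy-4-[2-(3-methoxyphenyl)ethyl]phenyl}[4-(benzyloxy)phenyl]methanone | COc1cccc(CCc2cc(OC)c(C(=O)c3ccc(OCc4ccccc4)cc3)c(O)c2Cc2ccc(OCc3ccccc3)cc2)c1 | intermediate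
24 | 2,6-bis(4-hydroxybenzyl)-3-methoxy-5-[2-(3-methoxyphenyl)ethyl]phenol | COc1cccc(CCc2cc(OC)c(Cc3ccc(O)cc3)c(O)c2Cc2ccc(O)cc2)c1 | target

**Step count**

Total: 13 steps. Longest linear sequence: 10 steps (steps 1, 3, 6, 7, 8, 9, 10, 11, 12, 13; the branch through steps 4 and 5 is equally long).

**Steps most likely to fail**

1. Step 10. The acetate may migrate by the 1,3 course to an allenyl acetate, the ynone may tie up the catalyst, or the carbene may be consumed before CO insertion, so that ring B does not close. The fallback sets out from enone 9, uses the benzannulation only in its established terminal-alkyne form and introduces the B4 substituent afterwards, returning to the route at target 24. Ethynylmagnesium bromide with CeCl3 adds to 9 to give 3-[4-(benzyloxy)benzyl]-2-[2-(3-methoxyphenyl)ethyl]pent-1-en-4-yn-3-ol F1. Acetylation (Ac2O, DMAP, Et3N) gives 3-[4-(benzyloxy)benzyl]-2-[2-(3-methoxyphenyl)ethyl]pent-1-en-4-yn-3-yl acetate F2. [Rh(CO)2Cl]2 under CO then closes ring B to 2-[4-(benzyloxy)benzyl]-5-hydroxy-3-[2-(3-methoxyphenyl)ethyl]phenyl acetate F3, with B4 still unsubstituted. Mitsunobu methylation gives 2-[4-(benzyloxy)benzyl]-5-methoxy-3-[2-(3-methoxyphenyl)ethyl]phenyl acetate F4, and methanolysis (K2CO3, MeOH) gives 2-[4-(benzyloxy)benzyl]-5-methoxy-3-[2-(3-methoxyphenyl)ethyl]phenol F5, whose only free ortho position is B4. Magnesium-mediated ortho-formylation (MgCl2, Et3N, paraformaldehyde, MeCN, reflux) gives 3-[4-(benzyloxy)benzyl]-2-hydroxy-6-methoxy-4-[2-(3-methoxyphenyl)ethyl]benzaldehyde F6. Commercial 4-(benzyloxy)phenylmagnesium bromide (excess) adds to give 2-[4-(benzyloxy)benzyl]-6-{[4-(benzyloxy)phenyl](hydroxy)methyl}-5-methoxy-3-[2-(3-methoxyphenyl)ethyl]phenol F7. Hydrogenolysis over Pd/C (H2, EtOH/AcOH) removes the benzhydrylic hydroxyl and both benzyl ethers to reach 24.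

2. Step 6. Proton transfer from the benzylic α-CH2 of 9 to the acetylide (enolization instead of addition), or conjugate addition, may leave the carbinol unformed. The fallback builds the carbinol in the other order, on a ketone without acidic α-hydrogens; it sets out from Grignard reagent 8 (from bromide 4) and acetylide 13 (from 12) and returns at 15. Reagent 8 is formylated with DMF to 4-(3-methoxyphenyl)-2-methylidenebutanal F8. Lithium acetylide 13 adds to the aldehyde to give 6-[4-(benzyloxy)phenyl]-6-[(tert-butyldimethylsilyl)oxy]-2-[2-(3-methoxyphenyl)ethyl]hex-1-en-4-yn-3-ol F9. MnO2 oxidizes this to the cross-conjugated ketone 6-[4-(benzyloxy)phenyl]-6-[(tert-butyldimethylsilyl)oxy]-2-[2-(3-methoxyphenyl)ethyl]hex-1-en-4-yn-3-one F10. 4-(Benzyloxy)benzylmagnesium chloride F11, made from commercial 4-(benzyloxy)benzyl chloride and Mg, is then added with CeCl3 at −78 °C in 1,2 fashion to give 15.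

3. Step 13. Hydrogenation of the hindered, doubly ortho-substituted diaryl ketone may stall at the ketone or the carbinol once the benzyl ethers are gone, and forcing conditions may begin to saturate a ring. The fallback separates the deoxygenation from the debenzylation and does it by hydride chemistry; it sets out from 23 and returns at 24. Ethyl chloroformate and Et3N convert the phenol into 2-[4-(benzyloxy)benzoyl]-6-[4-(benzyloxy)benzyl]-3-methoxy-5-[2-(3-methoxyphenyl)ethyl]phenyl ethyl carbonate F12. NaBH4 in aqueous THF reduces the ketone, the carbonate shifts to the new alkoxide, an ortho-quinone methide forms and is reduced, giving 2,6-bis[4-(benzyloxy)benzyl]-3-methoxy-5-[2-(3-methoxyphenyl)ethyl]phenol F13. Plain hydrogenolysis (H2, Pd/C, EtOAc/MeOH) of the two benzyl ethers gives 24.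

**Further compounds**

F1 | step 10 | 3-[4-(benzyloxy)benzyl]-2-[2-(3-methoxyphenyl)ethyl]pent-1-en-4-yn-3-ol (racemic) | OC(Cc1ccc(OCc2ccccc2)cc1)(C#C)C(=C)CCc1cccc(OC)c1
F2 | step 10 | 3-[4-(benzyloxy)benzyl]-2-[2-(3-methoxyphenyl)ethyl]pent-1-en-4-yn-3-yl acetate (racemic) | CC(=O)OC(Cc1ccc(OCc2ccccc2)cc1)(C#C)C(=C)CCc1cccc(OC)c1
F3 | step 10 | 2-[4-(benzyloxy)benzyl]-5-hydroxy-3-[2-(3-methoxyphenyl)ethyl]phenyl acetate | COc1cccc(CCc2cc(O)cc(OC(C)=O)c2Cc2ccc(OCc3ccccc3)cc2)c1
F4 | step 10 | 2-[4-(benzyloxy)benzyl]-5-methoxy-3-[2-(3-methoxyphenyl)ethyl]phenyl acetate | COc1cccc(CCc2cc(OC)cc(OC(C)=O)c2Cc2ccc(OCc3ccccc3)cc2)c1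
F5 | step 10 | 2-[4-(benzyloxy)benzyl]-5-methoxy-3-[2-(3-methoxyphenyl)ethyl]phenol | COc1cccc(CCc2cc(OC)cc(O)c2Cc2ccc(OCc3ccccc3)cc2)c1
F6 | step 10 | 3-[4-(benzyloxy)benzyl]-2-hydroxy-6-methoxy-4-[2-(3-methoxyphenyl)ethyl]benzaldehyde | COc1cccc(CCc2cc(OC)c(C=O)c(O)c2Cc2ccc(OCc3ccccc3)cc2)c1
F7 | step 10 | 2-[4-(benzyloxy)benzyl]-6-{[4-(benzyloxy)phenyl](hydroxy)methyl}-5-methoxy-3-[2-(3-methoxyphenyl)ethyl]phenol (racemic) | COc1cccc(CCc2cc(OC)c(C(O)c3ccc(OCc4ccccc4)cc3)c(O)c2Cc2ccc(OCc3ccccc3)cc2)c1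
F8 | step 6 | 4-(3-methoxyphenyl)-2-methylidenebutanal | O=CC(=C)CCc1cccc(OC)c1
F9 | step 6 | 6-[4-(benzyloxy)phenyl]-6-[(tert-butyldimethylsilyl)oxy]-2-[2-(3-methoxyphenyl)ethyl]hex-1-en-4-yn-3-ol (racemic, diastereomer mixture) | OC(C#CC(O[Si](C)(C)C(C)(C)C)c1ccc(OCc2ccccc2)cc1)C(=C)CCc1cccc(OC)c1
F10 | step 6 | 6-[4-(benzyloxy)phenyl]-6-[(tert-butyldimethylsilyl)oxy]-2-[2-(3-methoxyphenyl)ethyl]hex-1-en-4-yn-3-one (racemic) | O=C(C#CC(O[Si](C)(C)C(C)(C)C)c1ccc(OCc2ccccc2)cc1)C(=C)CCc1cccc(OC)c1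
F11 | step 6 | 4-(benzyloxy)benzylmagnesium chloride | Cl[Mg]Cc1ccc(OCc2ccccc2)cc1
F12 | step 13 | 2-[4-(benzyloxy)benzoyl]-6-[4-(benzyloxy)benzyl]-3-methoxy-5-[2-(3-methoxyphenyl)ethyl]phenyl ethyl carbonate | COc1cccc(CCc2cc(OC)c(C(=O)c3ccc(OCc4ccccc4)cc3)c(OC(=O)OCC)c2Cc2ccc(OCc3ccccc3)cc2)c1
F13 | step 13 | 2,6-bis[4-(benzyloxy)benzyl]-3-methoxy-5-[2-(3-methoxyphenyl)ethyl]phenol | COc1cccc(CCc2cc(OC)c(Cc3ccc(OCc4ccccc4)cc3)c(O)c2Cc2ccc(OCc3ccccc3)cc2)c1
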